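## The problem

Target 42 is an elemane-type sesquiterpenoid in which all six carbons of the cyclohexane (C5–C10) are stereocentres, with a seventh, C1, in the oxirane on the quaternary C10. Numbering used throughout: C5 bears the acrolein unit C4(=C3H2)–C15HO, C6 the free hydroxyl, C7/C8 the cis-fused α-methylene-γ-lactone (C11=C13, C12, O8), C9 the methacrylate, C10 the methyl C14 and the oxirane C1–C2. The configuration is 1S,5R,6S,7R,8R,9S,10R: the C10 methyl, the C5 side chain and O6 lie on one face (called upper below), and C1, C11, O8 and O9 on the other. The ring has to be built around C10, a quaternary carbon flanked by the oxygenated C9, the branched C5 and the oxygenated exocyclic C1, and no ring substituent can be corrected by equilibration. C5 and C8 can be made in an open chain and are placed to control C10 and C1 during ring closure; once the ring exists, a tether from O8 can set C7 and the shape of the fused system can set C6 and C9. Three Michael acceptors (enal, α-methylene lactone, methacrylate) and a terminal epoxide exclude hydride, strong base, radicals, hydrogenation and strong acid at the end, so the three methylene groups and the ester must arrive late; in addition the C6 hydroxyl is γ to the C15 aldehyde and forms a lactol with it. The enabling feature is the array O9–C9–C10–C1–O: two oxygens 1,3 across the quaternary carbon are the retron of an isoxazoline C9=N–O–C1. An intramolecular nitrile oxide cycloaddition onto an (E)-C10=C1 alkene can therefore form C9–C10, the quaternary centre, the carbocycle and the oxirane C–O bond in one step.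

## Retrosynthesis

**Enal (42 ⇒ 39 ⇒ 38 ⇒ 37).** The C4=C3 bond is cut last: 42 comes from α-methylenation of the C15 aldehyde, which exists as lactol 39 with the C6 hydroxyl. Lactol 39 comes from diol 38 by oxidation of the primary alcohol only, and 38 from the bis-silyl ether 37. The alternative, allylic oxidation of an isopropenyl group, would require C4 as a ketone next to C5 (epimerisable) and an oxidant in the presence of the epoxide. A saturated CH2CH2O arm is simpler and is not a dipolarophile in the key step. The forward steps must stop the oxidation at the lactol and methylenate under mild amine base.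

**Ester and lactone methylene (37 ⇒ 36 ⇒ 33).** The methacrylate C–O bond and C11=C13 are cut next: acylation of the only free hydroxyl of 36, and Mannich/elimination methylenation of the saturated lactone 33. Both acceptors are thereby kept out of every hydride, radical and hydrogenation step.

**Oxirane and C9 carbinol (33 ⇒ 32 ⇒ 31 ⇒ 29).** The C9 alcohol comes from ketone 32, the oxirane C2–O bond from hydroxy tosylate 31, and 31 from isoxazoline 29 by N–O hydrogenolysis. Closing the oxirane from O1 onto C2 leaves C1 untouched, and doing so while C9 is still a carbonyl removes the competing closure of a C9 hydroxyl onto C2 (tetrahydrofuran). The precursor 29 holds C9 and O1 in one robust ring.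

**Lactone and C6 (29 ⇒ 28 ⇒ 27 ⇒ 26 ⇒ 24 ⇒ 23 ⇒ 22 ⇒ 21).** C7–C11 and C6–O are cut together: 5-exo radical cyclisation of the O8-tethered bromoacetal 24 onto C7 with oxygen trapping at C6 gives 26. Oxidation to keto lactone 27 erases the uncontrolled centres, and reduction gives 28. An epoxide opening would deliver carbon to the wrong carbon or face, and a Claisen shift from O8 would deliver it to C6. The tether guarantees the cis lactone. The forward reduction must bring hydrogen from the lower face, for which the isoxazoline-locked chair with its axial C10 methyl is used. Tosylate 23 and diol 22 lead back to cycloadduct 21.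

**Key disconnection (21 ⇒ 18).** C9–C10 and O–C1 are cut: isoxazoline 21 comes from oxime 18 through its nitrile oxide. This cut is preferred to any aldol or alkylation at C10 because it makes the quaternary carbon intramolecularly and fixes C1 in the same event. The precursor is an open chain with only two stereocentres (C5, C8). The forward step needs facial selectivity on the (E)-alkene.

**Chain adjustments (18 ⇒ 17 ⇒ 16 ⇒ 15 ⇒ 14).** Oxime from aldehyde 17, aldehyde from alcohol 16, the (Z)-C6=C7 alkene from alkyne 15 by semihydrogenation, and 15 from the cyclic p-methoxybenzylidene acetal 14 by reductive opening, which frees O9 and leaves O8 protected in one step.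

**C5 stereocentre (14 ⇒ 13 ⇒ 12 ⇒ 10).** C4–C5 is cut: ester 12 is the Johnson–Claisen product of enynol 10, whose carbinol centre (the future C1, later regenerated in step 15) is transferred to C5 while the (E)-C10=C1 alkene forms. Enolate alkylation cannot install C5, since both other substituents are sp2 carbons and a C6 aldehyde would be doubly activated toward epimerisation. Reduction and silylation give 13 and 14.

**Fragment union and chiral pool (10 ⇒ 5 + 9 ⇒ 4 ⇒ 3 ⇒ 2 ⇒ 1).** C5–C6 is cut by Sonogashira coupling of alkyne 5 with (E)-iodide 9. Both fragments come from (R)-but-3-yne-1,2-diol 4, so C8 and the relay centre C1 have one source. Fragment 5 is its acetal; 9 comes from the mono-PMB ether 7 by carboalumination–iodination. Diol 4 derives from (R)-solketal 1 via aldehyde 2 and alkyne 3.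

## Roads not taken

**Alternative 1:** The cut is C5–C6. In the forward sense aldehyde A1, which carries a γ,γ-disubstituted allylboronate with C10 cis to the borylmethyl carbon, would cyclise by intramolecular allylboration to cyclohexanol A2.
- Merits: a closed six-membered transition state sets C5 and C6 together; the C4 methylene and the C15 oxygen arrive in place; C6–OH is formed directly. In steps after ring closure, and in the handling of C6, this road is better than the chosen one, which needs an oxidation/reduction pair for C6.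
- Weak points: A1 must already contain C7, C8, C9 and the quaternary C10 as an acyclic array; the quaternary centre has to be made intermolecularly; the aldehyde is α-branched and epimerisable. The oxirane must later come from epoxidation of the C10 vinyl group, with no directing element and in competition with the 1,1-disubstituted alkene.
- What the chosen plan sets against it: C10 and C1 are formed with the ring, under control of two centres that are easy to install.

**Alternative 2:** The cut is C7–C11 plus C6–O. Bromoacetal A3 would give lactol ether A4 by tethered radical cyclisation with oxygen trapping.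
- Merits: the tether fixes the cis lactone and two adjacent bonds form at once. The reaction is good enough that the chosen route uses it as step 19, and A3 already carries the C9 oxygen, so no ketone reduction at C9 is needed; that is an advantage.
- Weak points: as the central step it builds neither the ring nor the quaternary carbon; the fully substituted cyclohexene A3 is the real problem and is left open. The C6 configuration is not controlled by the tether. A3 also carries a vinyl group and a 1,1-disubstituted alkene that can intercept radicals, and C1 is again left to a late epoxidation.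
- What the chosen plan sets against it: the same reaction is run on a conformationally locked tricycle with no other alkene, and C6 is then corrected through the ketone.

**Alternative 3:** The cut is C6–C7. The ketyl generated from aldehyde A5 with SmI2 would add to the tethered butenolide to give lactone A6.
- Merits: the lactone is present from the start at the right oxidation level, C6 and C7 are set in one reductive cyclisation, and the butenolide is a convergent building block. In oxidation-state economy at the lactone this is better than the chosen route.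
- Weak points: C5 in A5 is α to the aldehyde and allylic, hence prone to epimerisation and conjugation. The quaternary C10 is again acyclic. The required trans C6-OH/C7–C11 and cis C6-OH/C5 relationship depends on one of several possible ketyl transition states. The isopropenyl group needs a late allylic oxidation and the vinyl group a late, uncontrolled epoxidation.
- What the chosen plan sets against it: C5 is never α to a carbonyl, and C1 is set in the ring-forming step.

Key step: step 15

Remark on the chemistry: the acetal carbons of 5, 10–14 and 24–26 and the oxime geometry of 18 are carried as mixtures because each is destroyed later; CIP descriptors of C5 and C10 change along the route although the spatial arrangement does not.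

## Route

Step 1
Reactants: 1 (R)-solketal
Product: 2 (S)-2,2-dimethyl-1,3-dioxolane-4-carbaldehyde
Conditions: (COCl)2, DMSO, CH2Cl2, −78 °C; Et3N
Reagents that add atoms: none
Why: Swern oxidation of a primary alcohol; at −78 °C the α-alkoxy aldehyde should not epimerise and is used at once.

Step 2
Reactants: 2 (S)-2,2-dimethyl-1,3-dioxolane-4-carbaldehyde
Product: 3 (R)-4-ethynyl-2,2-dimethyl-1,3-dioxolane
Conditions: dimethyl (1-diazo-2-oxopropyl)phosphonate, K2CO3, MeOH, 0 °C → rt
Reagents that add atoms: Ohira–Bestmann reagent, COP(=O)(OC)C(=[N+]=[N-])C(C)=O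
Why: Ohira–Bestmann (Seyferth–Gilbert) homologation under mild carbonate conditions; the stereocentre is not touched (the descriptor changes only through CIP priorities).

Step 3
Reactants: 3 (R)-4-ethynyl-2,2-dimethyl-1,3-dioxolane
Product: 4 (R)-but-3-yne-1,2-diol
Conditions: Dowex 50W (H+ form), MeOH/H2O, rt
Reagents that add atoms: none
Why: acid-catalysed acetonide hydrolysis; no bond to the stereocentre is broken.

Step 4
Reactants: 4 (R)-but-3-yne-1,2-diol
Product: 5 (4R)-4-ethynyl-2-(4-methoxyphenyl)-1,3-dioxolane
Conditions: 4-MeOC6H4CH(OMe)2, PPTS (cat.), CH2Cl2, rt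
Reagents that add atoms: 4-methoxybenzaldehyde dimethyl acetal, COc1ccc(C(OC)OC)cc1
Why: acid-catalysed transacetalisation of a 1,2-diol; it protects O8 and O9 together and prepares their later differentiation (step 11).

Step 5
Reactants: 4 (R)-but-3-yne-1,2-diol
Product: 7 (R)-1-[(4-methoxybenzyl)oxy]but-3-yn-2-ol, via stannylene acetal 6 (not isolated)
Conditions: Bu2SnO, toluene, reflux (−H2O); then 4-MeOC6H4CH2Cl, Bu4NI (cat.), 80 °C
Reagents that add atoms: 4-methoxybenzyl chloride, COc1ccc(CCl)cc1
Why: stannylene-acetal monoalkylation; the tin acetal activates the primary oxygen, so the PMB group goes to O2 and the propargylic hydroxyl (future relay centre C1) stays free.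

Step 6
Reactants: 7 (R)-1-[(4-methoxybenzyl)oxy]but-3-yn-2-ol
Product: 9 (R,E)-4-iodo-1-[(4-methoxybenzyl)oxy]-3-methylbut-3-en-2-ol, via alkenylalane 8 (not isolated)
Conditions: AlMe3, Cp2ZrCl2, CH2Cl2, 0 °C → rt; then I2, THF, −30 °C
Reagents that add atoms: trimethylaluminium, C[Al](C)C; iodine, II
Why: zirconium-catalysed (Negishi) carboalumination adds methyl and aluminium syn across the terminal alkyne with methyl on the internal carbon (C10); iodinolysis with retention should give only the (E)-iodide.

Step 7
Reactants: 5 (4R)-4-ethynyl-2-(4-methoxyphenyl)-1,3-dioxolane; 9 (R,E)-4-iodo-1-[(4-methoxybenzyl)oxy]-3-methylbut-3-en-2-ol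
Product: 10 (2R,3E)-1-[(4-methoxybenzyl)oxy]-6-[(4R)-2-(4-methoxyphenyl)-1,3-dioxolan-4-yl]-3-methylhex-3-en-5-yn-2-ol
Conditions: Pd(PPh3)2Cl2 (cat.), CuI (cat.), Et3N, THF, rt
Reagents that add atoms: none
Why: Sonogashira coupling of a vinyl iodide with a terminal alkyne forms C5–C6 with retention of alkene geometry; the free allylic hydroxyl is tolerated.

Step 8
Reactants: 10 enynol (2R,3E)
Product: 12 ethyl (3S,4E)-6-[(4-methoxybenzyl)oxy]-3-{[(4R)-2-(4-methoxyphenyl)-1,3-dioxolan-4-yl]ethynyl}-4-methylhex-4-enoate, via ketene acetal 11 (not isolated)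
Conditions: MeC(OEt)3, EtCO2H (cat.), 135 °C, EtOH distilled off
Reagents that add atoms: triethyl orthoacetate, CCOC(C)(OCC)OCC
Why: Johnson–Claisen rearrangement; the suprafacial [3,3] shift through a chair with CH2OPMB equatorial forms C4–C5, gives the (E)-C10=C1 alkene and transfers the carbinol configuration to C5 (R carbinol plus E alkene gives 5S here, the arrangement called 5R in 42).

Step 9
Reactants: 12 ethyl ester
Product: 13 (3S,4E)-6-[(4-methoxybenzyl)oxy]-3-{[(4R)-2-(4-methoxyphenyl)-1,3-dioxolan-4-yl]ethynyl}-4-methylhex-4-en-1-ol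
Conditions: LiAlH4, THF, 0 °C
Reagents that add atoms: none
Why: hydride reduction of the ester to the primary alcohol (C15); acetal, PMB ether and the unactivated internal alkyne are inert at 0 °C.

Step 10
Reactants: 13 primary alcohol
Product: 14 tert-butyldiphenylsilyl ether of 13
Conditions: TBDPSCl, imidazole, DMF, rt
Reagents that add atoms: tert-butyl(chloro)diphenylsilane, CC(C)(C)[Si](Cl)(c1ccccc1)c1ccccc1
Why: silylation of a primary alcohol; TBDPS is chosen because it survives DDQ and CrO3/H2SO4 later.

Step 11
Reactants: 14 silyl ether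
Product: 15 (2R,5S,6E)-5-{2-[(tert-butyldiphenylsilyl)oxy]ethyl}-2,8-bis[(4-methoxybenzyl)oxy]-6-methyloct-6-en-3-yn-1-ol
Conditions: i-Bu2AlH, CH2Cl2, −78 → 0 °C
Reagents that add atoms: none
Why: reductive opening of the p-methoxybenzylidene acetal; aluminium binds the less hindered primary oxygen, which becomes the free C9–OH, and the PMB group stays on O8.

Step 12
Reactants: 15 enynol
Product: 16 (2R,3Z,5R,6E)-5-{2-[(tert-butyldiphenylsilyl)oxy]ethyl}-2,8-bis[(4-methoxybenzyl)oxy]-6-methylocta-3,6-dien-1-ol
Conditions: H2 (1 atm), Pd/CaCO3 poisoned with Pb(OAc)2 (Lindlar catalyst), quinoline, EtOAc, rt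
Reagents that add atoms: none
Why: Lindlar semihydrogenation; syn delivery of H2 gives the (Z)-C6=C7 alkene and the trisubstituted alkene is not reduced.

Step 13
Reactants: 16 dienol
Product: 17 (2R,3Z,5R,6E)-5-{2-[(tert-butyldiphenylsilyl)oxy]ethyl}-2,8-bis[(4-methoxybenzyl)oxy]-6-methylocta-3,6-dienal
Conditions: Dess–Martin periodinane, NaHCO3, CH2Cl2, 0 °C
Reagents that add atoms: none
Why: Dess–Martin oxidation under buffered conditions, fast and neutral, so the α-alkoxy β,γ-unsaturated aldehyde should neither epimerise at C8 nor move into conjugation; used crude.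

Step 14
Reactants: 17 dienal
Product: 18 oxime of 17
Conditions: NH2OH·HCl, pyridine, EtOH, 0 °C → rt
Reagents that add atoms: hydroxylamine hydrochloride, NO.Cl
Why: condensation of the aldehyde with hydroxylamine; the E/Z mixture is inconsequential.

Step 15
Reactants: 18 oxime
Product: 21 (3S,3aS,4R,7R)-4-{2-[(tert-butyldiphenylsilyl)oxy]ethyl}-7-[(4-methoxybenzyl)oxy]-3-{[(4-methoxybenzyl)oxy]methyl}-3a-methyl-3,3a,4,7-tetrahydro-2,1-benzisoxazole, via hydroximoyl chloride 19 (not isolated), via nitrile oxide 20 (not isolated)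
Conditions: aq. NaOCl, CH2Cl2 (0.005 M), 0 °C → rt
Reagents that add atoms: none
Why: NaOCl chlorinates the aldoxime to hydroximoyl chloride 19, which loses HCl to nitrile oxide 20; this adds to the (E)-C10=C1 alkene in a concerted, suprafacial [3+2] cycloaddition, the closest known reaction type being the intramolecular nitrile oxide–alkene cycloaddition that gives cyclohexane-fused isoxazolines from trisubstituted alkenes. The carbocycle (C5–C10) closes in the fused 6-exo mode through C9–C10 and the isoxazoline closes through O–C1; the (Z)-C6=C7 alkene cannot be reached by the dipole (it would give a three- or four-membered ring) and no other dipolarophile is present. C10 and C1 are set relative to each other by the alkene geometry: suprafacial addition to the E alkene places the C14 methyl and C2 cis on the isoxazoline, which is the 1S/10R relationship of 42. C10 is set relative to C5 by the allylic centre: the fused isoxazoline forces C1 pseudo-equatorial and the methyl pseudo-axial on the forming ring, the tether carbon C6 lies on the methyl side, and the C5 hydrogen then eclipses the C10=C1 bond while the C4 chain points anti to the incoming dipole, so C9 bonds to the face that puts methyl cis to the C5 chain. C8 reinforces this choice, because in that transition state its OPMB group is pseudo-equatorial, whereas attack on the other alkene face would place it syn-axial to the C10 methyl. The step therefore needs facial selectivity (secured by the matched C5 and C8 centres), regioselectivity (imposed by the tether) and suppression of furoxan dimerisation (high dilution).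

Step 16
Reactants: 21 cycloadduct
Product: 22 (3S,3aS,4R,7R)-4-{2-[(tert-butyldiphenylsilyl)oxy]ethyl}-3-(hydroxymethyl)-3a-methyl-3,3a,4,7-tetrahydro-2,1-benzisoxazol-7-ol
Conditions: DDQ, CH2Cl2/pH 7 buffer, 0 °C
Reagents that add atoms: none
Why: oxidative cleavage of both PMB ethers (benzylic hydride abstraction, then hydrolysis); silyl ether and isoxazoline are inert, and the low temperature limits oxidation of the allylic C8 alcohol.

Step 17
Reactants: 22 diol
Product: 23 C2 tosylate of 22 (C8–OH free)
Conditions: TsCl, Et3N, DMAP (cat.), CH2Cl2, 0 °C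
Reagents that add atoms: 4-toluenesulfonyl chloride, Cc1ccc(S(=O)(=O)Cl)cc1
Why: selective sulfonylation of the primary hydroxyl over the hindered secondary allylic one; the tosylate serves both as protection of O2 and as the leaving group for step 24.

Step 18
Reactants: 23 hydroxy tosylate
Product: 24 C8 O-(2-bromo-1-ethoxyethyl) acetal of 23
Conditions: ethyl vinyl ether, NBS, CH2Cl2, −40 → 0 °C
Reagents that add atoms: ethyl vinyl ether, C=COCC; N-bromosuccinimide, O=C1CCC(=O)N1Br
Why: bromoacetalisation; NBS brominates the electron-rich vinyl ether and the C8 hydroxyl captures the oxocarbenium ion, the ring alkene being far less nucleophilic.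

Step 19
Reactants: 24 bromoacetal
Product: 26 cyclised lactol ethyl ether with C6 hydroxyl (C6 and C12 epimers), via C6 hydroperoxide 25 (not isolated)
Conditions: Bu3SnH (slow addition), Et3B (cat.), dry air, toluene, 0 °C → rt; then PPh3
Reagents that add atoms: dioxygen, O=O
Why: Ueno–Stork 5-exo-trig radical cyclisation with oxygen trapping (oxygenative radical cyclisation); the C11 radical is held by the O8 tether and can only reach C7 from the lower face, so the new ring is cis-fused (C11 cis to O8). The C6 radical is captured by O2 and the hydroperoxide reduced by PPh3; the C6 and acetal configurations are irrelevant because both centres are oxidised next.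

Step 20
Reactants: 26 hydroxy lactol ether
Product: 27 keto lactone (C6 ketone and cis-fused 8,12-γ-lactone on the isoxazoline core)
Conditions: CrO3, H2SO4, H2O, acetone, 0 °C → rt
Reagents that add atoms: water, O
Why: Jones oxidation converts the secondary alcohol into the ketone and hydrolyses and oxidises the lactol ether to the γ-lactone, so all four diastereomers of 26 converge on one compound; tosylate, TBDPS ether and isoxazoline tolerate the reagent.

Step 21
Reactants: 27 keto lactone
Product: 28 C6 alcohol (hydroxyl axial on the upper face, cis to the C5 chain and the C10 methyl)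
Conditions: LiB(s-Bu)3H (L-Selectride), THF, −78 °C
Reagents that add atoms: none
Why: bulky-hydride ketone reduction; the isoxazoline fusion locks the carbocycle as a chair with the C10 methyl axial, which blocks the axial trajectory on the upper face. The hydride should therefore add equatorially from the lower face, where the flanking C7–C11 bond is tied back into the lactone, giving the axial 6S alcohol; lactone and isoxazoline are inert at −78 °C.

Step 22
Reactants: 28 C6 alcohol
Product: 29 C6 O-triethylsilyl ether of 28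
Conditions: TESOTf, 2,6-lutidine, CH2Cl2, −78 → 0 °C
Reagents that add atoms: triethylsilyl trifluoromethanesulfonate, CC[Si](CC)(CC)OS(=O)(=O)C(F)(F)F
Why: silylation with the reactive triflate masks the hindered axial hydroxyl, so that C9–OH is the only free hydroxyl in step 27.

Step 23
Reactants: 29 isoxazoline
Product: 31 β-hydroxy ketone (C9 ketone with C1–OH and C2–OTs), via hydroxy imine 30 (not isolated)
Conditions: H2 (1 atm), Raney Ni, B(OH)3, MeOH/H2O, rt
Reagents that add atoms: water, O
Why: hydrogenolysis of the isoxazoline N–O bond with buffered hydrolysis of the imine, the standard unmasking of a β-hydroxy ketone; no alkene is present at this stage and the α-carbon C10 is quaternary, so nothing can epimerise or dehydrate.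

Step 24
Reactants: 31 hydroxy tosylate
Product: 32 epoxy ketone (oxirane C1–C2 with C1 S)
Conditions: DBU, CH2Cl2, 0 °C → rt
Reagents that add atoms: none
Why: intramolecular Williamson (3-exo-tet) displacement of the primary tosylate by O1; C1 is not the reacting carbon, so the configuration set in step 15 is retained, and with C9 still a carbonyl no second hydroxyl can compete for C2.

Step 25
Reactants: 32 epoxy ketone
Product: 33 C9 alcohol (hydroxyl on the lower face, cis to O8)
Conditions: NaBH4, MeOH, −40 → −10 °C
Reagents that add atoms: none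
Why: borohydride reduction; the hydride should approach C9 on the convex upper face of the cis-fused bicycle, anti to the C8–O bond and to the C10 oxiranyl group, giving the 9S alcohol. Epoxide and lactone are inert.

Step 26
Reactants: 33 hydroxy lactone
Product: 36 α-methylene lactone with free C9–OH, via Mannich base 34 (not isolated), via ammonium iodide 35 (not isolated)
Conditions: LiN(i-Pr)2 (2.5 equiv), THF, −78 °C; CH2=NMe2+ I−, −78 → 0 °C; then MeI, MeOH, rt; then aq. NaHCO3, CH2Cl2
Reagents that add atoms: Eschenmoser's salt, C=[N+](C)C.[I-]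
Why: Eschenmoser methylenation: the lactone enolate (one extra equivalent of base for the C9 alkoxide) undergoes a Mannich reaction, then N-methylation and Hofmann-type elimination give C11=C13.

Step 27
Reactants: 36 hydroxy α-methylene lactone
Product: 37 C9 methacrylate
Conditions: methacrylic anhydride, Et3N, DMAP, CH2Cl2, 0 °C → rt
Reagents that add atoms: methacrylic anhydride, C=C(C)C(=O)OC(=O)C(C)=C
Why: DMAP-catalysed acylation of the only free hydroxyl; the conditions are non-nucleophilic enough for the epoxide and the methylene lactone.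

Step 28
Reactants: 37 bis-silyl ether
Product: 38 diol (C6–OH and C15–OH free)
Conditions: Bu4NF, AcOH, THF, rt
Reagents that add atoms: none
Why: fluoride desilylation buffered with acetic acid, so that the epoxide and the three acceptor groups are not exposed to basic fluoride or alkoxide.

Step 29
Reactants: 38 diol
Product: 39 lactol (C15 hemiacetal closed onto O6, both anomers)
Conditions: IBX, DMSO, rt
Reagents that add atoms: none
Why: IBX oxidation of a 1,4-diol; the primary alcohol is oxidised first and the aldehyde is captured by the cis C6 hydroxyl as a γ-lactol, which IBX does not oxidise further under these conditions.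

Step 30
Reactants: 39 lactol
Product: 42 target CNP0124638.3, via hydroxy aldehyde 40 (not isolated), via Mannich base 41 (not isolated)
Conditions: CH2=NMe2+ I−, Et3N, CH2Cl2, rt
Reagents that add atoms: Eschenmoser's salt, C=[N+](C)C.[I-]
Why: α-methylenation of an aldehyde by Mannich reaction and amine elimination, through the open hydroxy aldehyde in equilibrium with the lactol; C5 is β to the carbonyl and cannot epimerise, and conjugation in the enal should favour the open hydroxy aldehyde form.

## Compound list

1 | (R)-solketal, (R)-(2,2-dimethyl-1,3-dioxolan-4-yl)methanol | OC[C@@H]1COC(C)(C)O1 | starting material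
2 | (S)-2,2-dimethyl-1,3-dioxolane-4-carbaldehyde | O=C[C@@H]1COC(C)(C)O1 | intermediate
3 | (R)-4-ethynyl-2,2-dimethyl-1,3-dioxolane | C#C[C@@H]1COC(C)(C)O1 | intermediate
4 | (R)-but-3-yne-1,2-diol | C#C[C@@H](O)CO | intermediate
5 | (4R)-4-ethynyl-2-(4-methoxyphenyl)-1,3-dioxolane (both C2 epimers) | C#C[C@@H]1COC(c2ccc(OC)cc2)O1 | intermediate
6 | (R)-2,2-dibutyl-4-ethynyl-1,3,2-dioxastannolane (not isolated) | C#C[C@@H]1CO[Sn](CCCC)(CCCC)O1 | intermediate
7 | (R)-1-[(4-methoxybenzyl)oxy]but-3-yn-2-ol | C#C[C@@H](O)COCc1ccc(OC)cc1 | intermediate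
8 | (E)-alkenylalane from 7, dimethylaluminium alkoxide (not isolated) | C[Al](C)/C=C(\C)[C@H](COCc1ccc(OC)cc1)O[Al](C)C | intermediate
9 | (R,E)-4-iodo-1-[(4-methoxybenzyl)oxy]-3-methylbut-3-en-2-ol | I/C=C(\C)[C@@H](O)COCc1ccc(OC)cc1 | intermediate
10 | (2R,3E)-1-[(4-methoxybenzyl)oxy]-6-[(4R)-2-(4-methoxyphenyl)-1,3-dioxolan-4-yl]-3-methylhex-3-en-5-yn-2-ol | COc1ccc(COC[C@H](O)/C(C)=C/C#C[C@@H]2COC(c3ccc(OC)cc3)O2)cc1 | intermediate
11 | mixed ketene acetal of 10, O-(1-ethoxyvinyl) ether (not isolated) | C=C(OCC)O[C@@H](COCc1ccc(OC)cc1)/C(C)=C/C#C[C@@H]1COC(c2ccc(OC)cc2)O1 | intermediate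
12 | ethyl (3S,4E)-6-[(4-methoxybenzyl)oxy]-3-{[(4R)-2-(4-methoxyphenyl)-1,3-dioxolan-4-yl]ethynyl}-4-methylhex-4-enoate | CCOC(=O)C[C@H](C#C[C@@H]1COC(c2ccc(OC)cc2)O1)/C(C)=C/COCc1ccc(OC)cc1 | intermediate
13 | (3S,4E)-6-[(4-methoxybenzyl)oxy]-3-{[(4R)-2-(4-methoxyphenyl)-1,3-dioxolan-4-yl]ethynyl}-4-methylhex-4-en-1-ol | OCC[C@H](C#C[C@@H]1COC(c2ccc(OC)cc2)O1)/C(C)=C/COCc1ccc(OC)cc1 | intermediate
14 | tert-butyldiphenylsilyl ether of 13 | CC(C)(C)[Si](OCC[C@H](C#C[C@@H]1COC(c2ccc(OC)cc2)O1)/C(C)=C/COCc1ccc(OC)cc1)(c1ccccc1)c1ccccc1 | intermediate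
15 | (2R,5S,6E)-5-{2-[(tert-butyldiphenylsilyl)oxy]ethyl}-2,8-bis[(4-methoxybenzyl)oxy]-6-methyloct-6-en-3-yn-1-ol | CC(C)(C)[Si](OCC[C@H](C#C[C@H](CO)OCc1ccc(OC)cc1)/C(C)=C/COCc1ccc(OC)cc1)(c1ccccc1)c1ccccc1 | intermediate
16 | (2R,3Z,5R,6E)-5-{2-[(tert-butyldiphenylsilyl)oxy]ethyl}-2,8-bis[(4-methoxybenzyl)oxy]-6-methylocta-3,6-dien-1-ol | CC(C)(C)[Si](OCC[C@H](/C=C\[C@H](CO)OCc1ccc(OC)cc1)/C(C)=C/COCc1ccc(OC)cc1)(c1ccccc1)c1ccccc1 | intermediate
17 | (2R,3Z,5R,6E)-5-{2-[(tert-butyldiphenylsilyl)oxy]ethyl}-2,8-bis[(4-methoxybenzyl)oxy]-6-methylocta-3,6-dienal | O=C[C@H](OCc1ccc(OC)cc1)/C=C\[C@@H](CCO[Si](c1ccccc1)(c1ccccc1)C(C)(C)C)/C(C)=C/COCc1ccc(OC)cc1 | intermediate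
18 | oxime of 17 (C9 aldoxime, E/Z mixture; C8 R, C5 R) | ON=C[C@H](OCc1ccc(OC)cc1)/C=C\[C@@H](CCO[Si](c1ccccc1)(c1ccccc1)C(C)(C)C)/C(C)=C/COCc1ccc(OC)cc1 | intermediate
19 | hydroximoyl chloride of 18 (not isolated) | ON=C(Cl)[C@H](OCc1ccc(OC)cc1)/C=C\[C@@H](CCO[Si](c1ccccc1)(c1ccccc1)C(C)(C)C)/C(C)=C/COCc1ccc(OC)cc1 | intermediate
20 | nitrile oxide from 18 (not isolated) | [O-][N+]#C[C@H](OCc1ccc(OC)cc1)/C=C\[C@@H](CCO[Si](c1ccccc1)(c1ccccc1)C(C)(C)C)/C(C)=C/COCc1ccc(OC)cc1 | intermediate
21 | (3S,3aS,4R,7R)-4-{2-[(tert-butyldiphenylsilyl)oxy]ethyl}-7-[(4-methoxybenzyl)oxy]-3-{[(4-methoxybenzyl)oxy]methyl}-3a-methyl-3,3a,4,7-tetrahydro-2,1-benzisoxazole (C10 methyl cis to the C5 chain, trans to O8) | C12=NO[C@H](COCc3ccc(OC)cc3)[C@@]1(C)[C@H](CCO[Si](c3ccccc3)(c3ccccc3)C(C)(C)C)C=C[C@H]2OCc1ccc(OC)cc1 | intermediate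
22 | (3S,3aS,4R,7R)-4-{2-[(tert-butyldiphenylsilyl)oxy]ethyl}-3-(hydroxymethyl)-3a-methyl-3,3a,4,7-tetrahydro-2,1-benzisoxazol-7-ol | C12=NO[C@H](CO)[C@@]1(C)[C@H](CCO[Si](c3ccccc3)(c3ccccc3)C(C)(C)C)C=C[C@H]2O | intermediate
23 | C2 tosylate of 22: [(3S,3aS,4R,7R)-4-{2-[(tert-butyldiphenylsilyl)oxy]ethyl}-7-hydroxy-3a-methyl-3,3a,4,7-tetrahydro-2,1-benzisoxazol-3-yl]methyl 4-methylbenzenesulfonate | C12=NO[C@H](COS(=O)(=O)c3ccc(C)cc3)[C@@]1(C)[C@H](CCO[Si](c3ccccc3)(c3ccccc3)C(C)(C)C)C=C[C@H]2O | intermediate
24 | C8 O-(2-bromo-1-ethoxyethyl) acetal of 23 (both acetal epimers) | C12=NO[C@H](COS(=O)(=O)c3ccc(C)cc3)[C@@]1(C)[C@H](CCO[Si](c3ccccc3)(c3ccccc3)C(C)(C)C)C=C[C@H]2OC(CBr)OCC | intermediate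
25 | C6 hydroperoxide of the cyclised lactol ethyl ether (not isolated; C6 and C12 epimers; ring O8–C12–C11–C7 cis-fused) | C12=NO[C@H](COS(=O)(=O)c3ccc(C)cc3)[C@@]1(C)[C@H](CCO[Si](c3ccccc3)(c3ccccc3)C(C)(C)C)C(OO)[C@H]3CC(OCC)O[C@@H]23 | intermediate
26 | C6 alcohol of the cyclised lactol ethyl ether (C6 and C12 epimers; H7 and H8 cis) | C12=NO[C@H](COS(=O)(=O)c3ccc(C)cc3)[C@@]1(C)[C@H](CCO[Si](c3ccccc3)(c3ccccc3)C(C)(C)C)C(O)[C@H]3CC(OCC)O[C@@H]23 | intermediate
27 | keto lactone: isoxazoline core with C6 ketone, cis-fused 8,12-γ-lactone (C11 cis to O8), C2–OTs, C15–OTBDPS | C12=NO[C@H](COS(=O)(=O)c3ccc(C)cc3)[C@@]1(C)[C@H](CCO[Si](c3ccccc3)(c3ccccc3)C(C)(C)C)C(=O)[C@H]3CC(=O)O[C@@H]23 | intermediate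
28 | C6 alcohol of 27 (6-OH on the upper face, cis to the C5 chain and C10 methyl, trans to C11) | C12=NO[C@H](COS(=O)(=O)c3ccc(C)cc3)[C@@]1(C)[C@H](CCO[Si](c3ccccc3)(c3ccccc3)C(C)(C)C)[C@H](O)[C@H]3CC(=O)O[C@@H]23 | intermediate
29 | C6 O-triethylsilyl ether of 28 | C12=NO[C@H](COS(=O)(=O)c3ccc(C)cc3)[C@@]1(C)[C@H](CCO[Si](c3ccccc3)(c3ccccc3)C(C)(C)C)[C@H](O[Si](CC)(CC)CC)[C@H]3CC(=O)O[C@@H]23 | intermediate
30 | β-hydroxy imine from 29 (C9=NH, C1–OH; not isolated) | N=C1[C@@H]2OC(=O)C[C@@H]2[C@@H](O[Si](CC)(CC)CC)[C@@H](CCO[Si](c2ccccc2)(c2ccccc2)C(C)(C)C)[C@]1(C)[C@H](O)COS(=O)(=O)c1ccc(C)cc1 | intermediate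
31 | β-hydroxy ketone: C9 ketone, C1–OH, C2–OTs, 8,12-lactone, C6–OTES, C15–OTBDPS | O=C1[C@@H]2OC(=O)C[C@@H]2[C@@H](O[Si](CC)(CC)CC)[C@@H](CCO[Si](c2ccccc2)(c2ccccc2)C(C)(C)C)[C@]1(C)[C@H](O)COS(=O)(=O)c1ccc(C)cc1 | intermediate
32 | epoxy ketone: C9 ketone with the C1–C2 oxirane (C1 S) on C10 | O=C1[C@@H]2OC(=O)C[C@@H]2[C@@H](O[Si](CC)(CC)CC)[C@@H](CCO[Si](c2ccccc2)(c2ccccc2)C(C)(C)C)[C@]1(C)[C@H]1CO1 | intermediate
33 | C9 alcohol of 32 (9-OH on the lower face, cis to O8, trans to C10 methyl) | O[C@@H]1[C@@H]2OC(=O)C[C@@H]2[C@@H](O[Si](CC)(CC)CC)[C@@H](CCO[Si](c2ccccc2)(c2ccccc2)C(C)(C)C)[C@]1(C)[C@H]1CO1 | intermediate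
34 | C11 (dimethylamino)methyl lactone (C11 epimers; not isolated) | O[C@@H]1[C@@H]2OC(=O)C(CN(C)C)[C@@H]2[C@@H](O[Si](CC)(CC)CC)[C@@H](CCO[Si](c2ccccc2)(c2ccccc2)C(C)(C)C)[C@]1(C)[C@H]1CO1 | intermediate
35 | trimethylammonium iodide of 34 (not isolated) | O[C@@H]1[C@@H]2OC(=O)C(C[N+](C)(C)C)[C@@H]2[C@@H](O[Si](CC)(CC)CC)[C@@H](CCO[Si](c2ccccc2)(c2ccccc2)C(C)(C)C)[C@]1(C)[C@H]1CO1.[I-] | intermediate
36 | α-methylene lactone with free C9–OH, C6–OTES, C15–OTBDPS | O[C@@H]1[C@@H]2OC(=O)C(=C)[C@@H]2[C@@H](O[Si](CC)(CC)CC)[C@@H](CCO[Si](c2ccccc2)(c2ccccc2)C(C)(C)C)[C@]1(C)[C@H]1CO1 | intermediate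
37 | C9 methacrylate of 36 | C=C(C)C(=O)O[C@@H]1[C@@H]2OC(=O)C(=C)[C@@H]2[C@@H](O[Si](CC)(CC)CC)[C@@H](CCO[Si](c2ccccc2)(c2ccccc2)C(C)(C)C)[C@]1(C)[C@H]1CO1 | intermediate
38 | diol: C6–OH and C15–OH (C5 bears CH2CH2OH) | C=C(C)C(=O)O[C@@H]1[C@@H]2OC(=O)C(=C)[C@@H]2[C@@H](O)[C@@H](CCO)[C@]1(C)[C@H]1CO1 | intermediate
39 | lactol: C15 hemiacetal closed onto O6, cis-fused five-membered ring O6–C15–C4–C5–C6 (both anomers) | C=C(C)C(=O)O[C@@H]1[C@@H]2OC(=O)C(=C)[C@@H]2[C@H]2OC(O)C[C@H]2[C@]1(C)[C@H]1CO1 | intermediate
40 | open hydroxy aldehyde form of 39 (C5 bears CH2CHO; not isolated) | C=C(C)C(=O)O[C@@H]1[C@@H]2OC(=O)C(=C)[C@@H]2[C@@H](O)[C@@H](CC=O)[C@]1(C)[C@H]1CO1 | intermediate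
41 | C4 (dimethylamino)methyl aldehyde (C4 epimers; not isolated) | C=C(C)C(=O)O[C@@H]1[C@@H]2OC(=O)C(=C)[C@@H]2[C@@H](O)[C@@H](C(CN(C)C)C=O)[C@]1(C)[C@H]1CO1 | intermediate
42 | CNP0124638.3, (1S,5R,6S,7R,8R,9S,10R) in the skeleton numbering used here | C=C(C)C(=O)O[C@@H]1[C@@H]2OC(=O)C(=C)[C@@H]2[C@@H](O)[C@@H](C(=C)C=O)[C@]1(C)[C@H]1CO1 | target

## Step count and risks

Total: 30 steps. Longest linear sequence: 29 steps (steps 1–3 and 5–30 from 1; step 4 is the only step off this line).

**Step 15 (key step).** The closure onto a trisubstituted alkene creates a quaternary carbon and may be slow enough for the nitrile oxide to dimerise to the furoxan, or hypochlorite may chlorinate the electron-rich alkene before the dipole forms; facial selectivity could also fall short if the C5 chain does not hold the anti position. The fallback changes the dipole to a silyl nitronate, which does not dimerise. It sets out from alcohol 16: PPh3, I2 and imidazole give the primary iodide F1; NaNO2 in DMF gives the nitro compound F2; TMSCl and Et3N convert F2 into its silyl nitronate, which cyclises onto C10=C1 to the N-silyloxy isoxazolidine F3; TsOH eliminates trimethylsilanol from F3 and the route is rejoined at cycloadduct 21.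

**Step 8.** The p-methoxybenzylidene acetal may be lost or exchanged under hot carboxylic acid and ethanol, or the conjugated enyne may isomerise thermally before it rearranges. The fallback is an Ireland–Claisen rearrangement at low temperature. It sets out from enynol 10: Ac2O and pyridine give the acetate F4; LiN(i-Pr)2 and TMSCl at −78 °C followed by warming rearrange the silyl ketene acetal through the same chair to the acid F5; LiAlH4 reduction of F5 rejoins the route at alcohol 13.

**Step 19.** Three radical rates must be balanced: O2 may capture the C11 radical before it cyclises, Bu3SnH may reduce the C6 radical before O2 reaches it, and addition of the C11 radical to C9 of the isoxazoline C=N is a further competitor. The fallback separates ring closure from oxygenation. It sets out from hydroxy tosylate 23: N-iodosuccinimide and ethyl vinyl ether give the iodoacetal F6; Et3B-initiated iodine-atom-transfer cyclisation under argon gives the C6 iodide F7; Bu3SnH under air then converts the secondary iodide into the alcohol, rejoining the route at 26.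

**Step 21.** The C6 carbonyl is screened on both faces (C10 methyl above, C7–C11 bond below), so reduction may be slow; at higher temperature the basic hydride can expel the C8 carboxylate by E1cB through the C7 enolate, or lose facial selectivity. The fallback reduces one oxidation level earlier, where the β-leaving group is only an acetal alkoxide. It sets out from 26: Dess–Martin oxidation gives the keto lactol ether F8; LiB(s-Bu)3H gives the C6 alcohol F9; aqueous acetic acid hydrolyses the acetal to the lactol F10; Ag2CO3 on Celite oxidises the lactol selectively over the hindered C6 hydroxyl, rejoining the route at 28.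

**Step 24.** The C1 alkoxide is β to the C9 ketone on a quaternary α-carbon, so retro-aldol cleavage of C10–C1 may compete with ring closure. The fallback closes the ring without base. It sets out from 31: NaI in acetone exchanges the tosylate for iodide to give the iodohydrin F11; Ag2O activates the iodide and the neutral C1 hydroxyl closes the oxirane, rejoining the route at 32.

## Further compounds

F1 | step 15 | primary iodide from 16 (C9–I) | CC(C)(C)[Si](OCC[C@H](/C=C\[C@H](CI)OCc1ccc(OC)cc1)/C(C)=C/COCc1ccc(OC)cc1)(c1ccccc1)c1ccccc1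
F2 | step 15 | nitro compound (C9–NO2) | CC(C)(C)[Si](OCC[C@H](/C=C\[C@H](C[N+](=O)[O-])OCc1ccc(OC)cc1)/C(C)=C/COCc1ccc(OC)cc1)(c1ccccc1)c1ccccc1
F3 | step 15 | N-(trimethylsilyloxy)isoxazolidine (C9 epimers) | C12N(O[Si](C)(C)C)O[C@H](COCc3ccc(OC)cc3)[C@@]1(C)[C@H](CCO[Si](c3ccccc3)(c3ccccc3)C(C)(C)C)C=C[C@H]2OCc1ccc(OC)cc1
F4 | step 8 | acetate of 10 | CC(=O)O[C@@H](COCc1ccc(OC)cc1)/C(C)=C/C#C[C@@H]1COC(c2ccc(OC)cc2)O1
F5 | step 8 | (3S,4E)-carboxylic acid corresponding to ester 12 | OC(=O)C[C@H](C#C[C@@H]1COC(c2ccc(OC)cc2)O1)/C(C)=C/COCc1ccc(OC)cc1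
F6 | step 19 | C8 O-(1-ethoxy-2-iodoethyl) acetal of 23 | C12=NO[C@H](COS(=O)(=O)c3ccc(C)cc3)[C@@]1(C)[C@H](CCO[Si](c3ccccc3)(c3ccccc3)C(C)(C)C)C=C[C@H]2OC(CI)OCC
F7 | step 19 | cyclised lactol ethyl ether with C6 iodide (C6 and C12 epimers) | C12=NO[C@H](COS(=O)(=O)c3ccc(C)cc3)[C@@]1(C)[C@H](CCO[Si](c3ccccc3)(c3ccccc3)C(C)(C)C)C(I)[C@H]3CC(OCC)O[C@@H]23
F8 | step 21 | C6 ketone of the lactol ethyl ether (C12 epimers) | C12=NO[C@H](COS(=O)(=O)c3ccc(C)cc3)[C@@]1(C)[C@H](CCO[Si](c3ccccc3)(c3ccccc3)C(C)(C)C)C(=O)[C@H]3CC(OCC)O[C@@H]23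
F9 | step 21 | C6 alcohol (upper face) of the lactol ethyl ether | C12=NO[C@H](COS(=O)(=O)c3ccc(C)cc3)[C@@]1(C)[C@H](CCO[Si](c3ccccc3)(c3ccccc3)C(C)(C)C)[C@H](O)[C@H]3CC(OCC)O[C@@H]23
F10 | step 21 | C12 lactol with C6 alcohol | C12=NO[C@H](COS(=O)(=O)c3ccc(C)cc3)[C@@]1(C)[C@H](CCO[Si](c3ccccc3)(c3ccccc3)C(C)(C)C)[C@H](O)[C@H]3CC(O)O[C@@H]23
F11 | step 24 | iodohydrin (C1–OH, C2–I) of the C9 ketone | O=C1[C@@H]2OC(=O)C[C@@H]2[C@@H](O[Si](CC)(CC)CC)[C@@H](CCO[Si](c2ccccc2)(c2ccccc2)C(C)(C)C)[C@]1(C)[C@H](O)CI
A1 | alternative 1 | open-chain C6 aldehyde with C8/C9 acetonide, C7 CH2CO2tBu, quaternary C10 and the (pinacolato)borylmethyl alkene (C10 cis to C3) | O=C[C@@H](CC(=O)OC(C)(C)C)[C@H]1OC(C)(C)O[C@H]1[C@@](C)(C=C)/C=C(\CB1OC(C)(C)C(C)(C)O1)CO[Si](C)(C)C(C)(C)C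
A2 | alternative 1 | cyclohexanol with all six ring stereocentres set | CC1(C)O[C@@H]2[C@H](O1)[C@H](CC(=O)OC(C)(C)C)[C@@H](O)[C@@H](C(=C)CO[Si](C)(C)C(C)(C)C)[C@]2(C)C=C
A3 | alternative 2 | cyclohexenyl O8 bromoacetal with C9 OPMB, C10 vinyl and the C5 allyl silyl ether arm | COc1ccc(CO[C@@H]2[C@H](OC(CBr)OCC)C=C[C@@H](C(=C)CO[Si](C)(C)C(C)(C)C)[C@]2(C)C=C)cc1
A4 | alternative 2 | cis-fused bicyclic lactol ether with C6 hydroxyl | COc1ccc(CO[C@@H]2[C@@H]3OC(OCC)C[C@@H]3[C@@H](O)[C@@H](C(=C)CO[Si](C)(C)C(C)(C)C)[C@]2(C)C=C)cc1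
A5 | alternative 3 | C6 aldehyde tethered to the butenolide through C8, with C9 OTBS, quaternary C10 and C5 isopropenyl | O=C[C@@H](C(C)=C)[C@](C)(C=C)[C@H](O[Si](C)(C)C(C)(C)C)[C@@H]1OC(=O)C=C1
A6 | alternative 3 | cis-fused γ-lactone with C6 hydroxyl | CC(C)(C)[Si](C)(C)O[C@@H]1[C@@H]2OC(=O)C[C@@H]2[C@@H](O)[C@@H](C(C)=C)[C@]1(C)C=C
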